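The reading at 1.5 h lies later than the last larch reading at 40.0 min, and neither run reads substrate, so substrate has to be reckoned from side product A.

| setting | birch | larch | flask |
|---|---|---|---|
| substrate | 0.050 M | 0.050 M | 0.050 M |
| partner | 0.90 equiv | 0.60 equiv | 0.900 equiv |
| remark | the very flask that is asked about, followed so far | run made earlier |  |
| time |  |  | 1.5 h |

| run | time / min | target / % | side product A / % |
|---|---|---|---|
| birch | 1.33 | 0.3 | 2.5 |
| birch | 2.50 | 0 | 3.7 |
| birch | 5.00 | 0.1 | 7.4 |
| birch | 10.0 | 0.5 | 12.7 |
| birch | 20.0 | 0.5 | 21.1 |
| larch | 3.00 | 0 | 3.4 |
| larch | 5.00 | 0.1 | 4.3 |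
| larch | 10.0 | 0.4 | 8.2 |
| larch | 20.0 | 0.2 | 14.5 |
| larch | 40.0 | 0 | 22.9 |

(readings scatter by 0.5 percentage points)

- how much target the flask holds at 1.5 h, in percent of the substrate charged
- how much side product A the flask holds at 1.5 h, in percent of the substrate charged
- how much substrate the flask holds at 1.5 h, in percent of the substrate charged



Larch serves, since it runs longer than birch. At the pace of its first 20.0 min, side product A would reach the full charge in 138 min; at the pace of the next 20.0 min, in 238 min. If the rate follows c(substrate)·c(partner), the ratio of these two times, 0.579, tells how far that product fell between the stretches. A lost fraction of the charge lowers it by that fraction times 2.67, taking partner lost with substrate one for one, so by this estimate 15.8% of the substrate went in larch between the middles of the two stretches, while side product A rose 11.4%. Their ratio, side product A made per substrate lost, is the selectivity, read as 72.6% with the scatter of these readings, and it is frozen here.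

The forecast gives target 1.5%, side product A 46%, and substrate 52%, with “leaving substrate near 52%”. The selectivity applied to that side product A leaves substrate at 36.6%, which differs from the forecast.

The flask gives target 2.53%, side product A 42.0%, and substrate 41.7%.

    substrate + partner → side product A (k = 0.360 L mol⁻¹ min⁻¹)
    substrate + partner → intermediate A (k = 0.140 L mol⁻¹ min⁻¹)
    intermediate A → intermediate B (k = 0.00220 min⁻¹)
    intermediate B → side product B (k = 0.0180 min⁻¹)
    partner + intermediate A → target (k = 0.240 L mol⁻¹ min⁻¹)
    target → over-reaction product (k = 0.00510 min⁻¹)
    partner ⇌ dormant form (K = 2.40, k = 0.00390 min⁻¹)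

Dividing the flask's 42.0% of side product A by the selectivity leaves 42.1% of substrate, against 41.7% found. The neighbouring flask has 0.20 M of substrate, with the same equivalents and time, and holds 54.9% of side product A. The same division leaves 24.4% of substrate there, and the neighbouring flask holds 23.7%.

The readings were generated by integration with made-up constants; scatter was added.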